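**Strategy.** Ring A (C1–C5, C10; eremophilane numbering) is made one carbon short. (S)-3,4-Dimethylcyclopent-2-enone, obtained by desymmetrising a meso ketone, undergoes a Diels–Alder reaction with a 1-silyloxybutadiene to give a cis-hydrindenone whose five-membered ring is C2–C3–C4–C5–C10. In the key step its cyclopropanated C2=C10 silyl enol ether is opened by FeCl3: strain release inserts C1 between C2 and C10 and delivers the ring-A enone. The step exploits the C2 oxygen of ring A, which lies on a carbon flanked by C1 and β to ring-fusion carbon C10. The single bought stereocentre (C4) then relays C5, C9, C10, C7, C8 and C2 by substrate control.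

Key step: step 7

Remarks before the steps:
- Labels: eremophilane numbering of the target is used for all bicyclic compounds (ring A = C1–C5 and C10, ring B = C5–C10, C11–C13 = isopropenyl, methyls on C4 and C5). β is the face of the C5 methyl, α the opposite face. In 6–8, where C1 is not yet present, the other labels keep their meaning.
- Assumption: racemic enone 1, diene 5, Grignard reagent 14 and acid 16 are bought.
- Assumption: the (R,R) lithium amide is written for step 2; if its sense of induction on ketone 2 is the opposite, the (S,S) base is used and nothing else changes.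

Step 1
Reactants: 1 (±)-3,4-dimethylcyclopent-2-en-1-one
Product: 2 cis-3,4-dimethylcyclopentan-1-one (meso)
Conditions: H2 (1 atm), Pd/C, EtOAc, 23 °C
Reagents that add atoms: none
Why: Heterogeneous hydrogenation adds H2 to the enone C=C from the face anti to the C4 methyl, which should give the cis isomer, a meso compound on which both enantiomers of 1 converge.

Step 2
Reactants: 2 cis-3,4-dimethylcyclopentan-1-one
Product: 3 (3S,4S)-3,4-dimethyl-1-(trimethylsilyloxy)cyclopent-1-ene
Conditions: (R,R)-bis(1-phenylethyl)amine, n-BuLi, LiCl, TMSCl (internal quench), THF, −100 °C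
Reagents that add atoms: chlorotrimethylsilane, C[Si](C)(C)Cl
Why: A chiral lithium amide distinguishes the two enantiotopic α-methylene groups of the meso ketone (enantioselective deprotonation with internal silyl quench), which fixes the methyl-bearing carbon that becomes C4 of the target in the (S) configuration.

Step 3
Reactants: 3 (3S,4S)-3,4-dimethyl-1-(trimethylsilyloxy)cyclopent-1-ene
Product: 4 (S)-3,4-dimethylcyclopent-2-en-1-one
Conditions: Pd(OAc)2 (1.05 equiv), MeCN, 23 °C
Reagents that add atoms: none
Why: Saegusa–Ito oxidation: the divalent palladium enolate loses the C3 hydrogen by β-hydride elimination, which restores the enone and leaves C4 as the only stereocentre.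

Step 4
Reactants: 4 (S)-3,4-dimethylcyclopent-2-en-1-one; 5 (E)-1-(trimethylsilyloxy)buta-1,3-diene
Product: 6 cis-hydrindenone (3S,3aR,7R,7aS)-3,3a-dimethyl-7-(trimethylsilyloxy)-2,3,3a,4,7,7a-hexahydro-1H-inden-1-one (4β,5β-dimethyl; 9α-OTMS; 10β-H; Δ7)
Conditions: CH2Cl2, 15 kbar, 25 °C
Reagents that add atoms: none
Why: A normal-demand Diels–Alder reaction under high pressure should join the nucleophilic diene terminus to the enone β-carbon C5 (ortho rule) through an endo transition state on the face anti to the C4 methyl, so that the C5 methyl ends up cis to the C4 methyl and the C9 oxygen anti to the C5 methyl, while the cis ring fusion at C10 does not matter because C10 is erased in step 5.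

Step 5
Reactants: 6 cis-hydrindenone
Product: 7 bis-silyl ether (1S,4R,7aR)-1,7a-dimethyl-3,4-bis(trimethylsilyloxy)-2,4,7,7a-tetrahydro-1H-indene (C2=C10 silyl enol ether)
Conditions: TMSOTf, Et3N, CH2Cl2, 0 → 23 °C
Reagents that add atoms: trimethylsilyl trifluoromethanesulfonate, C[Si](C)(C)OS(=O)(=O)C(F)(F)F
Why: Soft enolisation with TMSOTf and Et3N under equilibrating conditions should give the more substituted silyl enol ether toward ring-fusion carbon C10 (thermodynamic control), which also erases the C10 centre set in step 4.

Step 6
Reactants: 7 bis-silyl ether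
Product: 8 siloxycyclopropane (7 with the methylene C1 bridging C2 and C10 on the α face; 2-OTMS and 9α-OTMS kept)
Conditions: Et2Zn, CH2I2, CH2Cl2, 0 °C
Reagents that add atoms: diiodomethane, ICI
Why: Furukawa-modified Simmons–Smith cyclopropanation: the electron-rich silyl enol ether reacts far faster than the isolated C7=C8 alkene, and the zinc carbenoid should add anti to the C5 methyl, although the two cyclopropane centres are lost again in step 7.

Step 7
Reactants: 8 siloxycyclopropane
Product: 10 hydroxy dienone (4S,4aR,8R)-8-hydroxy-4,4a-dimethyl-4,4a,5,8-tetrahydronaphthalen-2(3H)-one (9α-hydroxy-11,12,13-trinoreremophila-1(10),7-dien-2-one), via chloro ketone 9 (not isolated)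
Conditions: FeCl3 (2.2 equiv), DMF, 0 °C; 1 M HCl work-up; then NaOAc, MeOH, 65 °C
Reagents that add atoms: none
Why: FeCl3 (trivalent iron) oxidises the siloxycyclopropane by one electron to a cyclopropyloxy radical, whose strained internal C2–C10 bond undergoes β-scission to give the C2 ketone and the tertiary C10 radical of the enlarged ring, which takes chlorine from a second FeCl3; NaOAc then removes HCl through the C1 enolate to give the Δ1(10)-2-one. The closest known reaction type is the FeCl3 ring enlargement of 1-siloxybicyclo[n.1.0]alkanes to cycloalk-2-enones (Ito–Saegusa ring enlargement). No ring is closed: ring A arises from the five-membered ring C2–C3–C4–C5–C10 by insertion of C1 between C2 and C10, driven by release of cyclopropane strain. No stereocentre is created; C2 and C10 become sp2, and C4, C5 and C9 are not touched. The step needs cleavage of the internal and not the external cyclopropane bond, which is secured by the larger strain relief and by the tertiary ring-fusion radical that results; it also needs the alkene at C1=C10, which is secured because chloride sits on C10 and only the C1 hydrogens are acidified by the ketone.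

Step 8
Reactants: 10 hydroxy dienone
Product: 11 epoxy enone (7α,8α-epoxy-9α-hydroxy-11,12,13-trinoreremophil-1(10)-en-2-one)
Conditions: VO(acac)2 (cat.), t-BuOOH, CH2Cl2, 0 → 23 °C
Reagents that add atoms: tert-butyl hydroperoxide, CC(C)(C)OO
Why: Vanadium-catalysed hydroxyl-directed epoxidation should deliver oxygen to C7=C8 syn to the 9α-hydroxyl, which is also the face anti to the C5 methyl, and should leave the electron-poor C1=C10 enone alkene alone.

Step 9
Reactants: 11 epoxy enone
Product: 12 epoxy decalone (7α,8α-epoxy-9α-hydroxy-10α-H-11,12,13-trinoreremophilan-2-one; trans-decalin)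
Conditions: H2 (1 atm), [Ir(cod)(PCy3)(py)]PF6 (cat.), CH2Cl2, 23 °C
Reagents that add atoms: none
Why: Hydroxyl-directed homogeneous hydrogenation: the cationic iridium catalyst bound to the 9α-OH should add H2 to the α face of C1=C10, which gives the 10α-H trans-decalin.

Step 10
Reactants: 12 epoxy decalone
Product: 13 epoxy diol (7α,8α-epoxy-10α-H-11,12,13-trinoreremophilane-2α,9α-diol)
Conditions: LiBH(s-Bu)3, THF, −78 °C; aq. NH4Cl
Reagents that add atoms: none
Why: The bulky borohydride should attack the ring-A cyclohexanone from the equatorial direction, because the axial path is hindered by the axial hydrogens at C4 and C10, and so give the axial 2α-alcohol.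

Step 11
Reactants: 13 epoxy diol; 14 isopropenylmagnesium bromide
Product: 15 triol (10α-H-eremophil-11-ene-2α,8α,9α-triol; 7β-isopropenyl)
Conditions: CuI (cat.), THF, −30 → 0 °C
Reagents that add atoms: none
Why: Copper-catalysed Grignard opening of the epoxide should follow the Fürst–Plattner rule, with trans-diaxial attack at C7 from the β face (the carbon remote from O9) and inversion there, which gives the axial 7β-isopropenyl group next to the axial 8α-hydroxyl.

Step 12
Reactants: 15 triol; 16 (E)-3-methylpent-2-enoic acid
Product: 19 target ester (2S,4S,5R,7R,8R,9S,10R)-2,8-dihydroxyeremophil-11-en-9-yl (2E)-3-methylpent-2-enoate, via acid chloride 17 (not isolated), via stannylene acetal 18 (not isolated)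
Conditions: 16, (COCl)2, cat. DMF, CH2Cl2, 23 °C; 15, Bu2SnO, toluene, 110 °C; then mix, 0 → 23 °C
Reagents that add atoms: none
Why: Regioselective acylation through a dibutylstannylene acetal: the tin acetal forms on the cis-8α,9α-diol and raises the nucleophilicity of its equatorial oxygen O9 over the axial, more hindered O8 and the untouched 2-OH, and the base-free acid chloride keeps the (E)-enoate intact.

**Compound list**

1 | (±)-3,4-dimethylcyclopent-2-en-1-one | CC1CC(=O)C=C1C | starting material
2 | cis-3,4-dimethylcyclopentan-1-one (meso) | C[C@H]1CC(=O)C[C@H]1C | intermediate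
3 | (3S,4S)-3,4-dimethyl-1-(trimethylsilyloxy)cyclopent-1-ene | C[Si](C)(C)OC1=C[C@@H](C)[C@@H](C)C1 | intermediate
4 | (S)-3,4-dimethylcyclopent-2-en-1-one | O=C1C=C(C)[C@@H](C)C1 | intermediate
5 | (E)-1-(trimethylsilyloxy)buta-1,3-diene | C=C/C=C/O[Si](C)(C)C | starting material
6 | (3S,3aR,7R,7aS)-3,3a-dimethyl-7-(trimethylsilyloxy)-2,3,3a,4,7,7a-hexahydro-1H-inden-1-one | O=C1C[C@H](C)[C@@]2(C)CC=C[C@@H](O[Si](C)(C)C)[C@@H]12 | intermediate
7 | (1S,4R,7aR)-1,7a-dimethyl-3,4-bis(trimethylsilyloxy)-2,4,7,7a-tetrahydro-1H-indene | C[Si](C)(C)OC1=C2[C@H](O[Si](C)(C)C)C=CC[C@]2(C)[C@@H](C)C1 | intermediate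
8 | siloxycyclopropane (C1 methylene across C2–C10 of 7, α face) | C[Si](C)(C)O[C@@]12C[C@@]13[C@H](O[Si](C)(C)C)C=CC[C@]3(C)[C@@H](C)C2 | intermediate
9 | 10-chloro-9α-hydroxy-11,12,13-trinoreremophil-7-en-2-one (10α-chloro epimer drawn; either epimer eliminates) | O=C1C[C@@]2(Cl)[C@H](O)C=CC[C@]2(C)[C@@H](C)C1 | intermediate (not isolated)
10 | (4S,4aR,8R)-8-hydroxy-4,4a-dimethyl-4,4a,5,8-tetrahydronaphthalen-2(3H)-one | O=C1C=C2[C@H](O)C=CC[C@]2(C)[C@@H](C)C1 | intermediate
11 | 7α,8α-epoxy-9α-hydroxy-11,12,13-trinoreremophil-1(10)-en-2-one | O=C1C=C2[C@H](O)[C@@H]3O[C@@H]3C[C@]2(C)[C@@H](C)C1 | intermediate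
12 | 7α,8α-epoxy-9α-hydroxy-10α-H-11,12,13-trinoreremophilan-2-one | O=C1C[C@H]2[C@H](O)[C@@H]3O[C@@H]3C[C@]2(C)[C@@H](C)C1 | intermediate
13 | 7α,8α-epoxy-10α-H-11,12,13-trinoreremophilane-2α,9α-diol | O[C@@H]1C[C@H]2[C@H](O)[C@@H]3O[C@@H]3C[C@]2(C)[C@@H](C)C1 | intermediate
14 | isopropenylmagnesium bromide | C=C(C)[Mg]Br | starting material
15 | 10α-H-eremophil-11-ene-2α,8α,9α-triol | C=C(C)[C@H]1C[C@]2(C)[C@@H](C)C[C@H](O)C[C@H]2[C@H](O)[C@@H]1O | intermediate
16 | (E)-3-methylpent-2-enoic acid | CC/C(C)=C/C(=O)O | starting material
17 | (E)-3-methylpent-2-enoyl chloride | CC/C(C)=C/C(=O)Cl | intermediate (not isolated)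
18 | 8,9-O-dibutylstannylene acetal of 15 | C=C(C)[C@H]1C[C@]2(C)[C@@H](C)C[C@H](O)C[C@H]2[C@@H]3O[Sn](CCCC)(CCCC)O[C@H]13 | intermediate (not isolated)
19 | (2S,4S,5R,7R,8R,9S,10R)-2,8-dihydroxyeremophil-11-en-9-yl (2E)-3-methylpent-2-enoate | C=C(C)[C@H]1C[C@]2(C)[C@@H](C)C[C@H](O)C[C@H]2[C@H](OC(=O)/C=C(\C)CC)[C@@H]1O | target

**Totals.** Total step count: 12. Longest linear sequence: 12 steps (1 → 19).

**Steps most likely to fail**

1. Step 4 (Diels–Alder). The cycloaddition may be too slow, because the dienophile carbon C5 is fully substituted, and the silyloxydiene may polymerise before it adds. Fallback, an annulation in stages in place of the cycloaddition: from 4, a Hosomi–Sakurai allylation (allyltrimethylsilane, TiCl4, CH2Cl2, −78 °C; anti to the C4 methyl) whose titanium enolate is trapped in the same flask with acrolein should give aldol adduct F1. Ring-closing metathesis with second-generation Grubbs catalyst should close ring B to hydroxy ketone F2. The C10 epimers of F2 are equivalent for the route, but the C9 configuration rests on the aldol step and the unwanted C9 epimer would be separated here. TMSOTf and Et3N then silylate the alcohol and enolise the ketone toward C10, which brings the material back at 7.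

2. Step 5 (enol ether). Enolisation may go toward C3 and not C10, or the 9-silyloxy group may be lost by β-elimination. Fallback, a carbenoid homologation of the ketone that needs no enol ether of 6: from 6, addition of dibromomethyllithium (CH2Br2, lithium tetramethylpiperidide, THF, −78 °C) to the C2 ketone should give dibromomethyl carbinol F3. n-BuLi (2 equiv, −78 °C) turns F3 into a β-oxido carbenoid that rearranges with migration of the more substituted carbon C10. This is again a one-carbon enlargement of the five-membered ring. The resulting lithium enolate is trapped with TMSCl as ring-enlarged enol ether F4. Saegusa–Ito oxidation (Pd(OAc)2, MeCN) followed by aqueous HCl places the alkene at C1=C10, frees the 9-hydroxyl and returns to the route at 10.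

3. Step 11 (epoxide opening). Trans-diaxial attack at C7 runs past the axial C5 methyl, so the opening may be slow and base-induced isomerisation of the epoxide to an allylic alcohol may compete. Fallback, introduction of the isopropenyl group in two stages through a slimmer nucleophile: from 13, opening with lithium acetylide–ethylenediamine complex (DMSO, 25 °C) should give alkynyl triol F5 by the same trans-diaxial course. Zirconium-catalysed methylalumination (AlMe3, Cp2ZrCl2, ClCH2CH2Cl; Negishi carboalumination) adds methyl to the internal alkyne carbon, and protonolysis of the alkenylalane with water gives the isopropenyl group, which returns to the route at 15.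

**Further compounds**

F1 | step 4 | aldol adduct: 3-allyl-2-(1-hydroxyprop-2-enyl)-3,4-dimethylcyclopentan-1-one (C10 epimers, desired C9 epimer) | O=C1C[C@H](C)[C@@](C)(CC=C)C1[C@H](O)C=C
F2 | step 4 | hydroxy ketone: 7-hydroxy-3,3a-dimethyl-2,3,3a,4,7,7a-hexahydro-1H-inden-1-one (9α-OH, C10 epimers) | O=C1C[C@H](C)[C@@]2(C)CC=C[C@@H](O)C12
F3 | step 5 | dibromomethyl carbinol: 1-(dibromomethyl)-3,3a-dimethyl-7-(trimethylsilyloxy)-2,3,3a,4,7,7a-hexahydro-1H-inden-1-ol (C2 epimers) | OC1(C(Br)Br)C[C@H](C)[C@@]2(C)CC=C[C@@H](O[Si](C)(C)C)[C@@H]12
F4 | step 5 | ring-enlarged enol ether: 2,9α-bis(trimethylsilyloxy)-10β-H-11,12,13-trinoreremophila-1,7-diene | C[Si](C)(C)OC1=C[C@@H]2[C@H](O[Si](C)(C)C)C=CC[C@]2(C)[C@@H](C)C1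
F5 | step 11 | alkynyl triol: 7β-ethynyl-10α-H-11,12,13-trinoreremophilane-2α,8α,9α-triol | C#C[C@H]1C[C@]2(C)[C@@H](C)C[C@H](O)C[C@H]2[C@H](O)[C@@H]1O
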